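**Retrosynthetic overview**

- The target is a (12R) flavone whose C3 and O2' are bridged by C11H2–C12H(CMe2OH) into an oxepine (ring atoms C2, C3, C11, C12, O, C2', C1'). C11–C12 is the only sp3–sp3 C–C bond of that ring and sits next to the ether oxygen.
- C11–C12 is therefore taken back to a C11=C12 cyclic enol ether, with C12 set by asymmetric hydrogenation. The enol ether is cut by ring-closing metathesis between a 3-vinyl group and a 1-substituted vinyl ether on O2'.
- The vinyl ether comes from Tebbe methylenation of a 2'-O aryl ester that also protects O2'. The 3-vinyl group comes from Stille coupling of a 3-iodoflavone, and the pyranone ring from iodocyclisation of an aryl ynone (ring A acid + ring B alkyne).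
- The two prenyl groups are added last (debenzylation, 6,8-diiodination, twofold Stille coupling), followed by MOM removal, so that no other alkene is present during metathesis and hydrogenation.
- Ring order: rings A and B are bought, ring C (pyranone) is closed by iodocyclisation, and the oxepine by metathesis.

Key step: step 12

Remark on numbering: flavone numbering is used; C11 is the CH2 on C3, C12 the stereocentre, C13 the carbinol carbon.

Remark on step 13: whichever enantiomer of the phosphinooxazoline ligand delivers hydrogen to the Si face of C12 is taken; the first run shows the sense.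

Remark on the ring A source: 2,4,6-trihydroxybenzaldehyde is used so that the acid is reached by oxidation, which avoids hydrolysis of a doubly ortho-substituted benzoate ester.

**Route**

Step 1
Reactants: 1 2,4,6-trihydroxybenzaldehyde
Product: 2 2,4,6-tris(benzyloxy)benzaldehyde
Conditions: BnBr (3.6 equiv), K2CO3, DMF, 60 °C
Reagents that add atoms: benzyl bromide, BrCc1ccccc1
Why: Williamson ether synthesis; carbonate in warm DMF should also alkylate the two hydrogen-bonded ortho hydroxyls, and the formyl group lowers the nucleophilicity of the ring carbons so that O-alkylation is preferred over C-alkylation.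

Step 2
Reactants: 2 2,4,6-tris(benzyloxy)benzaldehyde
Product: 3 2,4,6-tris(benzyloxy)benzoic acid
Conditions: NaClO2, NaH2PO4, 2-methylbut-2-ene (excess), t-BuOH–THF–H2O, 0 °C → rt
Reagents that add atoms: sodium chlorite, [Na+].[O-]Cl=O
Why: Pinnick oxidation; chlorous acid should oxidise the hindered aldehyde without touching the benzyl ethers, and the excess alkene traps the hypochlorous acid that could otherwise chlorinate the electron-rich ring.

Step 3
Reactants: 4 2,4-dihydroxybenzaldehyde
Product: 5 2-hydroxy-4-(methoxymethoxy)benzaldehyde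
Conditions: MOMCl (1.05 equiv), K2CO3, acetone, 0 °C → rt
Reagents that add atoms: chloromethyl methyl ether, COCCl
Why: Selective Williamson-type alkylation; the 4-hydroxyl is the more acidic and accessible phenol while the 2-hydroxyl is held in a hydrogen bond to the aldehyde, so one equivalent of the chloride should etherify O4 only.

Step 4
Reactants: 5 2-hydroxy-4-(methoxymethoxy)benzaldehyde
Product: 6 2-ethynyl-5-(methoxymethoxy)phenol
Conditions: dimethyl (1-diazo-2-oxopropyl)phosphonate (1.5 equiv), K2CO3 (3 equiv), MeOH, rt
Reagents that add atoms: dimethyl (1-diazo-2-oxopropyl)phosphonate, CC(=O)C(=[N+]=[N-])P(=O)(OC)OC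
Why: Seyferth–Gilbert homologation in the Ohira–Bestmann variant; methoxide deacetylates the reagent, the diazomethylphosphonate anion adds to the aldehyde, and loss of dimethyl phosphate and N2 with a 1,2-shift gives the terminal alkyne, the free phenol being carried as its phenoxide with excess base and reagent.

Step 5
Reactants: 7 2-hydroxy-2-methylpropanoic acid
Product: 9 2-methyl-2-[(triethylsilyl)oxy]propanoic acid, via triethylsilyl ester 8 (not isolated)
Conditions: TESOTf (2.2 equiv), 2,6-lutidine, CH2Cl2, 0 °C → rt; then MeOH–H2O, rt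
Reagents that add atoms: triethylsilyl trifluoromethanesulfonate, CC[Si](CC)(CC)OS(=O)(=O)C(F)(F)F
Why: Silylation of both the tertiary hydroxyl and the carboxyl group by the silyl triflate, followed by selective solvolysis of the much more labile silyl ester in neutral aqueous methanol, which should leave the tertiary silyl ether in place.

Step 6
Reactants: 6 2-ethynyl-5-(methoxymethoxy)phenol; 9 2-methyl-2-[(triethylsilyl)oxy]propanoic acid
Product: 10 2-ethynyl-5-(methoxymethoxy)phenyl 2-methyl-2-[(triethylsilyl)oxy]propanoate
Conditions: DCC, DMAP (0.2 equiv), CH2Cl2, 0 °C → rt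
Reagents that add atoms: none
Why: Steglich esterification; DMAP transfers the carbodiimide-activated hindered acyl group to the phenol, and the ester both masks the future O2' (making it non-nucleophilic towards the alkyne in the later iodocyclisation) and already carries C12, C13 and the two methyl groups.

Step 7
Reactants: 3 2,4,6-tris(benzyloxy)benzoic acid; 10 2-ethynyl-5-(methoxymethoxy)phenyl 2-methyl-2-[(triethylsilyl)oxy]propanoate
Product: 12 5-(methoxymethoxy)-2-{3-oxo-3-[2,4,6-tris(benzyloxy)phenyl]prop-1-yn-1-yl}phenyl 2-methyl-2-[(triethylsilyl)oxy]propanoate (aryl ynone), via acid chloride 11 (not isolated)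
Conditions: (COCl)2, DMF (cat.), CH2Cl2, 0 °C → rt, evaporate; then 10, PdCl2(PPh3)2 (2 mol%), CuI (4 mol%), Et3N, THF, rt
Reagents that add atoms: none
Why: Acid chloride formation followed by acyl Sonogashira coupling; zerovalent palladium inserts into the aroyl C–Cl bond, the copper acetylide transmetallates and reductive elimination gives the ynone at room temperature, where the aryl ester, silyl ether and MOM ether should be untouched.

Step 8
Reactants: 12 aryl ynone
Product: 13 2-[5,7-bis(benzyloxy)-3-iodo-4-oxo-4H-chromen-2-yl]-5-(methoxymethoxy)phenyl 2-methyl-2-[(triethylsilyl)oxy]propanoate (3-iodoflavone)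
Conditions: ICl (1.2 equiv), CH2Cl2, −78 °C; aq Na2S2O3
Reagents that add atoms: iodine monochloride, ClI
Why: Electrophilic iodocyclisation of an ortho-alkoxyaryl ynone; ICl activates the triple bond, an ortho benzyloxy oxygen of ring A attacks the aryl-bearing alkyne carbon 6-endo-dig and chloride removes the benzyl group from the oxonium ion, closing ring C with iodine at C3, ring A being symmetrical so that either ortho ether gives the same product and the acylated O2' being unable to compete by 5-endo closure to a benzofuran.

Step 9
Reactants: 13 3-iodoflavone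
Product: 14 2-[5,7-bis(benzyloxy)-3-ethenyl-4-oxo-4H-chromen-2-yl]-5-(methoxymethoxy)phenyl 2-methyl-2-[(triethylsilyl)oxy]propanoate
Conditions: tributyl(vinyl)stannane (1.3 equiv), Pd(PPh3)4 (5 mol%), toluene, 100 °C
Reagents that add atoms: tributyl(vinyl)stannane, C=C[Sn](CCCC)(CCCC)CCCC
Why: Stille coupling; oxidative addition of the electron-poor C3–I bond to zerovalent palladium, vinyl transfer from tin and reductive elimination run under neutral conditions that should spare the aryl ester and the silyl ether.

Step 10
Reactants: 14 3-vinylflavone aryl ester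
Product: 15 5,7-bis(benzyloxy)-3-ethenyl-2-[4-(methoxymethoxy)-2-({3-methyl-3-[(triethylsilyl)oxy]but-1-en-2-yl}oxy)phenyl]-4H-chromen-4-one
Conditions: Cp2Ti(μ-CH2)(μ-Cl)AlMe2 (1.3 equiv), pyridine, THF–toluene, −40 → 0 °C; aq NaOH
Reagents that add atoms: Tebbe reagent Cp2Ti(μ-CH2)(μ-Cl)AlMe2, C[Al](C)C[Ti](Cl)(C1C=CC=C1)C1C=CC=C1
Why: Tebbe methylenation; the titanium methylidene adds to the activated aryl ester carbonyl through an oxatitanacyclobutane and cycloreverts to the 1-aryloxyvinyl ether, while the C4 carbonyl, a poorly electrophilic pyranone carbonyl flanked by the 5-benzyloxy and 3-vinyl groups, should be left alone by a small excess of reagent at low temperature.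

Step 11
Reactants: 15 silyl-protected enol ether
Product: 16 5,7-bis(benzyloxy)-3-ethenyl-2-{2-[(3-hydroxy-3-methylbut-1-en-2-yl)oxy]-4-(methoxymethoxy)phenyl}-4H-chromen-4-one
Conditions: TBAF (1.2 equiv), THF, 0 °C → rt
Reagents that add atoms: none
Why: Fluoride-induced desilylation; fluoride attacks silicon and frees the tertiary alcohol under basic conditions that the acid-sensitive aryl vinyl ether, the MOM ether and the benzyl ethers should tolerate.

Step 12
Reactants: 16 3-vinylflavone with the 2'-O-(3-hydroxy-3-methylbut-1-en-2-yl) enol ether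
Product: 17 5,7-bis(benzyloxy)-4'-(methoxymethoxy)flavone with C3 and O2' bridged by C11H=C12(CMe2OH) (oxepine-fused cyclic enol ether)
Conditions: second-generation Grubbs catalyst RuCl2(=CHPh)(PCy3)(H2IMes) (10 mol%), toluene (0.005 M), 80 °C, argon sweep
Reagents that add atoms: none
Why: The ruthenium benzylidene first exchanges with the unhindered 3-vinyl group to give an alkylidene at C11, which adds (2+2) to the neighbouring C12=CH2 enol ether and cycloreverts to the C11=C12 bond and a ruthenium methylidene that carries the chain, ethylene being lost over the cycle. The closest known reaction type is ring-closing metathesis of alkene-tethered 1-substituted vinyl ethers to cyclic enol ethers with N-heterocyclic-carbene ruthenium catalysts. The oxepine (C2, C3, C11, C12, O, C2', C1') closes as a seven-membered ring by intramolecular alkene metathesis in which both terminal CH2 groups are expelled and the new double bond is endocyclic. No stereocentre is formed, and the ring fixes the geometry of the trisubstituted alkene. The step needs ring closure to win over dimerisation at the vinyl group and over capture of the catalyst as an unreactive alkoxycarbene at the enol ether; the cis C2=C3 bond and the C2–C1' bond hold the two alkenes within reach, the free tertiary hydroxyl keeps C12 less crowded than a silyl ether would, high dilution and removal of ethylene favour closure, and no other alkene (no prenyl group yet) is present.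

Step 13
Reactants: 17 oxepine-fused cyclic enol ether
Product: 18 (12R)-5,7-bis(benzyloxy)-4'-(methoxymethoxy)flavone with C3 and O2' bridged by C11H2–C12H(CMe2OH)
Conditions: H2 (50 bar), [Ir(cod)(L)]BArF (2 mol%; L = 4-tert-butyl-2-[2-(diphenylphosphanyl)phenyl]-4,5-dihydro-1,3-oxazole, enantiomer chosen for the 12R product; BArF = B[3,5-(CF3)2C6H3]4), CH2Cl2, rt
Reagents that add atoms: none
Why: Iridium-catalysed asymmetric hydrogenation of a trisubstituted cyclic enol ether that is also an allylic alcohol; the alkene binds to the cationic iridium dihydride with the tertiary hydroxyl as a second contact, the tert-butyl group of the chosen oxazoline enantiomer blocks one quadrant so that hydrogen is delivered to the Si face of C12 (O > C13 > C11) and C12 becomes R, while the tetrasubstituted C2=C3 bond of the pyranone and the benzyl ethers should not be touched by this homogeneous catalyst.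

Step 14
Reactants: 18 (12R)-dibenzyl ether
Product: 19 (12R)-5,7-dihydroxy-4'-(methoxymethoxy)flavone with the C11H2–C12H(CMe2OH) bridge from C3 to O2'
Conditions: H2 (1 atm), 10% Pd/C, EtOAc–MeOH, rt
Reagents that add atoms: none
Why: Hydrogenolysis of benzyl aryl ethers on palladium; the C12–O bond is not benzylic and the pyranone C2=C3 bond is not reduced at atmospheric pressure, so only the two benzyl groups should be lost and C12 is unaffected.

Step 15
Reactants: 19 (12R)-5,7-diol
Product: 20 (12R)-5,7-dihydroxy-6,8-diiodo-4'-(methoxymethoxy)flavone with the C11H2–C12H(CMe2OH) bridge from C3 to O2'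
Conditions: NIS (2.05 equiv), DMF, 0 °C, dark
Reagents that add atoms: N-iodosuccinimide, O=C1CCC(=O)N1I
Why: Electrophilic aromatic iodination; the free 5,7-dihydroxy ring A is far more nucleophilic than the dialkoxy ring B conjugated to the pyranone, so two equivalents of the reagent should go to C6 and C8, the only open positions of ring A.

Step 16
Reactants: 20 (12R)-6,8-diiodide
Product: 21 (12R)-5,7-dihydroxy-4'-(methoxymethoxy)-6,8-bis(3-methylbut-2-en-1-yl)flavone with the C11H2–C12H(CMe2OH) bridge from C3 to O2'
Conditions: tributyl(3-methylbut-2-en-1-yl)stannane (3 equiv), Pd(PPh3)4 (10 mol%), DMF, 90 °C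
Reagents that add atoms: tributyl(3-methylbut-2-en-1-yl)stannane, CC(C)=CC[Sn](CCCC)(CCCC)CCCC
Why: Twofold Stille coupling with an allylic stannane; each aryl–palladium iodide takes the allyl group from tin and reductive elimination at the unsubstituted terminus should give the linear prenyl groups, free ortho hydroxyls and the remote stereocentre being tolerated under these neutral conditions.

Step 17
Reactants: 21 (12R)-diprenyl MOM ether
Product: 22 CNP0328977.2, (12R)-5,7,4'-trihydroxy-6,8-bis(3-methylbut-2-en-1-yl)flavone with the C11H2–C12H(CMe2OH) bridge from C3 to O2'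
Conditions: 3 M HCl (aq), MeOH, rt
Reagents that add atoms: none
Why: Acid-catalysed acetal exchange; the MOM acetal is cleaved to the phenol and dimethoxymethane by dilute acid in methanol at room temperature, conditions mild enough that cyclisation of the ortho-prenylphenols to chromans and ionisation of the tertiary alcohol should not compete, and C12, an ether carbon with no adjacent carbonyl, is configurationally stable.

**Compound list**

1 | 2,4,6-trihydroxybenzaldehyde | O=Cc1c(O)cc(O)cc1O | starting material
2 | 2,4,6-tris(benzyloxy)benzaldehyde | O=Cc1c(OCc2ccccc2)cc(OCc2ccccc2)cc1OCc1ccccc1 | intermediate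
3 | 2,4,6-tris(benzyloxy)benzoic acid | OC(=O)c1c(OCc2ccccc2)cc(OCc2ccccc2)cc1OCc1ccccc1 | intermediate
4 | 2,4-dihydroxybenzaldehyde | O=Cc1ccc(O)cc1O | starting material
5 | 2-hydroxy-4-(methoxymethoxy)benzaldehyde | O=Cc1ccc(OCOC)cc1O | intermediate
6 | 2-ethynyl-5-(methoxymethoxy)phenol | C#Cc1ccc(OCOC)cc1O | intermediate
7 | 2-hydroxy-2-methylpropanoic acid | CC(C)(O)C(=O)O | starting material
8 | triethylsilyl 2-methyl-2-[(triethylsilyl)oxy]propanoate | CC[Si](CC)(CC)OC(=O)C(C)(C)O[Si](CC)(CC)CC | intermediate (not isolated)
9 | 2-methyl-2-[(triethylsilyl)oxy]propanoic acid | CC[Si](CC)(CC)OC(C)(C)C(=O)O | intermediate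
10 | 2-ethynyl-5-(methoxymethoxy)phenyl 2-methyl-2-[(triethylsilyl)oxy]propanoate | C#Cc1ccc(OCOC)cc1OC(=O)C(C)(C)O[Si](CC)(CC)CC | intermediate
11 | 2,4,6-tris(benzyloxy)benzoyl chloride | ClC(=O)c1c(OCc2ccccc2)cc(OCc2ccccc2)cc1OCc1ccccc1 | intermediate (not isolated)
12 | 5-(methoxymethoxy)-2-{3-oxo-3-[2,4,6-tris(benzyloxy)phenyl]prop-1-yn-1-yl}phenyl 2-methyl-2-[(triethylsilyl)oxy]propanoate | O=C(C#Cc1ccc(OCOC)cc1OC(=O)C(C)(C)O[Si](CC)(CC)CC)c1c(OCc2ccccc2)cc(OCc2ccccc2)cc1OCc1ccccc1 | intermediate
13 | 2-[5,7-bis(benzyloxy)-3-iodo-4-oxo-4H-chromen-2-yl]-5-(methoxymethoxy)phenyl 2-methyl-2-[(triethylsilyl)oxy]propanoate | O=c1c(I)c(-c2ccc(OCOC)cc2OC(=O)C(C)(C)O[Si](CC)(CC)CC)oc2cc(OCc3ccccc3)cc(OCc3ccccc3)c12 | intermediate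
14 | 2-[5,7-bis(benzyloxy)-3-ethenyl-4-oxo-4H-chromen-2-yl]-5-(methoxymethoxy)phenyl 2-methyl-2-[(triethylsilyl)oxy]propanoate | O=c1c(C=C)c(-c2ccc(OCOC)cc2OC(=O)C(C)(C)O[Si](CC)(CC)CC)oc2cc(OCc3ccccc3)cc(OCc3ccccc3)c12 | intermediate
15 | 5,7-bis(benzyloxy)-3-ethenyl-2-[4-(methoxymethoxy)-2-({3-methyl-3-[(triethylsilyl)oxy]but-1-en-2-yl}oxy)phenyl]-4H-chromen-4-one | O=c1c(C=C)c(-c2ccc(OCOC)cc2OC(=C)C(C)(C)O[Si](CC)(CC)CC)oc2cc(OCc3ccccc3)cc(OCc3ccccc3)c12 | intermediate
16 | 5,7-bis(benzyloxy)-3-ethenyl-2-{2-[(3-hydroxy-3-methylbut-1-en-2-yl)oxy]-4-(methoxymethoxy)phenyl}-4H-chromen-4-one | O=c1c(C=C)c(-c2ccc(OCOC)cc2OC(=C)C(C)(C)O)oc2cc(OCc3ccccc3)cc(OCc3ccccc3)c12 | intermediate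
17 | 5,7-bis(benzyloxy)-4'-(methoxymethoxy)flavone bridged from C3 to O2' by C11H=C12(CMe2OH) | c1ccccc1COc1cc(OCc2ccccc2)c2c(c1)oc1c(c2=O)C=C(C(C)(C)O)Oc2cc(OCOC)ccc2-1 | intermediate
18 | (12R)-5,7-bis(benzyloxy)-4'-(methoxymethoxy)flavone bridged from C3 to O2' by C11H2–C12H(CMe2OH) | c1ccccc1COc1cc(OCc2ccccc2)c2c(c1)oc1c(c2=O)C[C@H](C(C)(C)O)Oc2cc(OCOC)ccc2-1 | intermediate
19 | (12R)-5,7-dihydroxy-4'-(methoxymethoxy) bridged flavone | Oc1cc(O)c2c(c1)oc1c(c2=O)C[C@H](C(C)(C)O)Oc2cc(OCOC)ccc2-1 | intermediate
20 | (12R)-5,7-dihydroxy-6,8-diiodo-4'-(methoxymethoxy) bridged flavone | Oc1c(I)c(O)c2c(c1I)oc1c(c2=O)C[C@H](C(C)(C)O)Oc2cc(OCOC)ccc2-1 | intermediate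
21 | (12R)-5,7-dihydroxy-4'-(methoxymethoxy)-6,8-bis(3-methylbut-2-en-1-yl) bridged flavone | CC(C)=CCc1c(O)c(CC=C(C)C)c2oc3c(c(=O)c2c1O)C[C@H](C(C)(C)O)Oc1cc(OCOC)ccc1-3 | intermediate
22 | CNP0328977.2 | CC(C)=CCc1c(O)c(CC=C(C)C)c2oc3c(c(=O)c2c1O)C[C@H](C(C)(C)O)Oc1cc(O)ccc1-3 | target

**Step count**

Total steps: 17. Longest linear sequence: 14 (steps 3, 4 and 6 to 17, from 2,4-dihydroxybenzaldehyde).

**Steps most likely to fail**

Step 12 (ring-closing metathesis). The 1,1-disubstituted enol ether next to a fully substituted carbinol carbon may be too hindered for the ruthenium alkylidene. Turnover would then go to homodimerisation at the 3-vinyl group, or the catalyst would be lost as an unreactive alkoxycarbene. The fallback makes the C11=C12 bond by carbonyl olefination instead of alkene metathesis and needs neither the Tebbe step nor the acyclic enol ether. It sets out from 14, which is treated with the Takai–Utimoto titanium ethylidene reagent (TiCl4, TMEDA, Zn, PbCl2 cat., CH3CHBr2, THF, 65 °C). In this known olefinic ester cyclisation the titanium alkylidene forms at the vinyl group with loss of propene and olefinates the aryl ester carbonyl intramolecularly, which should give the triethylsilyl ether of the oxepine-fused enol ether F1. TBAF in THF then removes the silyl group and the route is rejoined at 17.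

Step 13 (asymmetric hydrogenation). The trisubstituted enol ether, conjugated and flanked by a quaternary carbon, may be reduced slowly or with poor facial selectivity, and acid formed from the iridium hydride may hydrolyse the enol ether. The fallback sets C12 by asymmetric epoxidation and stereospecific ring opening. It sets out from 13. Stille coupling with tributyl(3-methylbut-2-en-1-yl)stannane (Pd(PPh3)4, DMF, 90 °C) should give the 3-prenylflavone aryl ester F2. Shi epoxidation (KHSO5, K2CO3 buffer, MeCN–dimethoxymethane–H2O, 0 °C) with the ketone enantiomer that delivers the (S)-epoxide, expected to be the one from L-fructose, should give the (S)-epoxide F3; the electron-rich prenyl alkene reacts far faster than the pyranone C2=C3 bond. K2CO3 in MeOH then cleaves the aryl ester, and the freed 2'-phenoxide opens the epoxide at the secondary carbon C12 in a 7-exo-tet closure with inversion. This gives the (12R) oxepine with the tertiary alcohol, and the route is rejoined at 18.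

Step 10 (Tebbe methylenation). The titanium methylidene may also attack the C4 carbonyl or engage the 3-vinyl group, so that methylenation of the ester is not clean. The fallback builds the enol ether by addition to an alkyne instead of by carbonyl olefination. It sets out from 14. K2CO3 in MeOH at room temperature should cleave the aryl ester to the 2'-hydroxy-3-vinylflavone F4. Markovnikov hydrophenoxylation of 2-methylbut-3-yn-2-ol (3 equiv) catalysed by monovalent gold (Ph3PAuNTf2, 5 mol%, toluene, 50 °C), a known addition of phenols to terminal alkynes, then puts the 3-hydroxy-3-methylbut-1-en-2-yl group on O2'. The route is rejoined at 16 with step 11 saved.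

**Further compounds**

F1 | step 12 | triethylsilyl ether of 17 (5,7-bis(benzyloxy)-4'-(methoxymethoxy)flavone bridged from C3 to O2' by C11H=C12(CMe2OSiEt3)) | c1ccccc1COc1cc(OCc2ccccc2)c2c(c1)oc1c(c2=O)C=C(C(C)(C)O[Si](CC)(CC)CC)Oc2cc(OCOC)ccc2-1
F2 | step 13 | 2-[5,7-bis(benzyloxy)-3-(3-methylbut-2-en-1-yl)-4-oxo-4H-chromen-2-yl]-5-(methoxymethoxy)phenyl 2-methyl-2-[(triethylsilyl)oxy]propanoate | O=c1c(CC=C(C)C)c(-c2ccc(OCOC)cc2OC(=O)C(C)(C)O[Si](CC)(CC)CC)oc2cc(OCc3ccccc3)cc(OCc3ccccc3)c12
F3 | step 13 | 2-[5,7-bis(benzyloxy)-3-{[(2S)-3,3-dimethyloxiran-2-yl]methyl}-4-oxo-4H-chromen-2-yl]-5-(methoxymethoxy)phenyl 2-methyl-2-[(triethylsilyl)oxy]propanoate | O=c1c(C[C@@H]2OC2(C)C)c(-c2ccc(OCOC)cc2OC(=O)C(C)(C)O[Si](CC)(CC)CC)oc2cc(OCc3ccccc3)cc(OCc3ccccc3)c12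
F4 | step 10 | 5,7-bis(benzyloxy)-3-ethenyl-2-[2-hydroxy-4-(methoxymethoxy)phenyl]-4H-chromen-4-one | O=c1c(C=C)c(-c2ccc(OCOC)cc2O)oc2cc(OCc3ccccc3)cc(OCc3ccccc3)c12
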